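**Plan**

- Cuts: C4–C7 (key step), then the ring alkene C1=C2 (metathesis), C10=C11 (Wittig), O–C11 with C10–Br (bromoetherification), and the two ring C–halogen bonds.
- Forward: enal 3 and silyloxyfuran 5 give aldehyde–butenolide 7; methylenation and ring-closing metathesis close the cyclohexene; epoxide, bromohydrin and bromochloride follow; the lactone is opened to a (Z)-dienol, taken to the diol monoacetate, and the oxane is closed last.
- Stereochemistry: C4 comes from the amine catalyst and C7 from the syn topicity of the same step. C1/C2 come from a reagent-controlled epoxidation followed by two stereospecific displacements. C8 comes from an A(1,3)-controlled hydroxyl-directed epoxidation, and C10 from the chair of the final ring closure.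
- Enabling feature: in the oxane, C7 carries the ring oxygen, a methyl group and C8–C9–C10 in a row, which is O1–C5(Me)–C4–C3–C2 of a 5-methylfuran-2-ol. Ring carbon C4 is a CH between two CH2 groups, i.e. the β-carbon of an enal whose CH2–CHO arm becomes C3–C2, so the aldehyde carbon ends as the brominated C2.

Key step: step 3

Remark: locants follow the bisabolane skeleton: C1 (CMeCl), C2 (CHBr), C3, C4 (ring CH), C5, C6; C7 (O–C–Me), C8 (CHOAc), C9, C10 (CHBr), C11 (CMe2).
Remark: the syn topicity in step 3 and the facial sense of the dioxirane in step 6 are assigned from transition-state models, not from memory of a specific result; both are assumptions of this proposal.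

**Route**

Step 1
Reactants: 1 (E)-but-2-enal; 2 2-methylhexa-1,5-diene
Product: 3 (2E)-6-methylhepta-2,6-dienal
Conditions: phosphine-free Ru–NHC isopropoxybenzylidene metathesis catalyst (2 mol%), 1 (4 equiv), CH2Cl2, 40 °C
Reagents that add atoms: none
Why: Cross-metathesis; only the monosubstituted alkene of 2 exchanges with the enal, the 1,1-disubstituted alkene is too hindered to engage, and the conjugated product should form as the E isomer.

Step 2
Reactants: 4 5-methylfuran-2(3H)-one (α-angelica lactone)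
Product: 5 trimethyl[(5-methylfuran-2-yl)oxy]silane
Conditions: TMSCl, Et3N, MeCN, 0 °C to rt
Reagents that add atoms: chlorotrimethylsilane C[Si](C)(C)Cl
Why: Soft enolisation and O-silylation of the butenolide give the aromatic 2-silyloxyfuran; no stereocentre is involved.

Step 3
Reactants: 3 (2E)-6-methylhepta-2,6-dienal; 5 trimethyl[(5-methylfuran-2-yl)oxy]silane
Product: 7 (3S)-6-methyl-3-[(2R)-2-methyl-5-oxo-2,5-dihydrofuran-2-yl]hept-6-enal, via iminium salt 6 (not isolated)
Conditions: (2R,5R)-5-benzyl-2-tert-butyl-3-methylimidazolidin-4-one (20 mol%), 2,4-dinitrobenzoic acid (20 mol%), H2O (2 equiv), CH2Cl2, −70 °C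
Reagents that add atoms: none
Why: Iminium-catalysed vinylogous Mukaiyama–Michael reaction: enal 3 condenses with the imidazolidinone to the (E)-iminium salt 6, whose β-carbon (future C4) is attacked by C5 of silyloxyfuran 5 (future C7); loss of the silyl group to water and hydrolysis return the catalyst and the aldehyde. The closest known reaction type is the amine-catalysed addition of 5-alkyl-2-silyloxyfurans to β-alkyl enals, which gives γ,γ-disubstituted butenolides next to a tertiary centre. No ring is closed; the step forms the C4–C7 bond. C4 is set by the catalyst, whose benzyl group covers one face of the iminium ion so that the (2R,5R) enantiomer should give (S) at C4. C7 is set by the relative topicity of an open antiperiplanar transition state (furan C4 anti to the iminium α-carbon) in which the small ring oxygen, not the C5 methyl group, takes the crowded position between the iminium chain and the alkenyl chain; this places lactone oxygen and chain syn along the C8–C7–C4–C3 backbone and gives (R) at C7. The step needs 1,4- over 1,2-addition and attack through furan C5 rather than C3, both secured by the soft γ-nucleophile and the hindered iminium carbon, and the unactivated 1,1-disubstituted alkene of 3 should stay out.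

Step 4
Reactants: 7 (3S)-6-methyl-3-[(2R)-2-methyl-5-oxo-2,5-dihydrofuran-2-yl]hept-6-enal
Product: 8 (5R)-5-methyl-5-[(4S)-7-methylocta-1,7-dien-4-yl]furan-2(5H)-one
Conditions: Ph3PCH3Br, KHMDS, THF, −78 to 0 °C
Reagents that add atoms: methyltriphenylphosphonium bromide C[P+](c1ccccc1)(c1ccccc1)c1ccccc1.[Br-]
Why: Wittig methylenation of the aldehyde; the lactone carbonyl is inert to the ylide at low temperature and neither stereocentre is touched (C4 is β to the aldehyde).

Step 5
Reactants: 8 (5R)-5-methyl-5-[(4S)-7-methylocta-1,7-dien-4-yl]furan-2(5H)-one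
Product: 9 (5R)-5-methyl-5-[(1S)-4-methylcyclohex-3-en-1-yl]furan-2(5H)-one
Conditions: Ru–NHC benzylidene metathesis catalyst (2nd generation, 3 mol%), CH2Cl2 (0.01 M), 40 °C
Reagents that add atoms: none
Why: Ring-closing metathesis of the 1,7-diene closes the six-membered ring as the trisubstituted C1=C2 alkene; the electron-poor, hindered butenolide alkene should not take part, and the position of the new double bond is what makes C4 the ring stereocentre.

Step 6
Reactants: 9 (5R)-5-methyl-5-[(1S)-4-methylcyclohex-3-en-1-yl]furan-2(5H)-one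
Product: 10 (5R)-5-methyl-5-[(1S,4S,6R)-1-methyl-7-oxabicyclo[4.1.0]heptan-4-yl]furan-2(5H)-one
Conditions: D-fructose-derived ketone catalyst (1,2:4,5-di-O-isopropylidene-D-erythro-2,3-hexodiulo-2,6-pyranose, 30 mol%), Oxone, K2CO3, Bu4NHSO4, MeCN–dimethoxymethane/aq. borate–EDTA buffer, 0 °C
Reagents that add atoms: potassium peroxymonosulfate (Oxone) [K+].[O-]S(=O)(=O)OO
Why: Shi epoxidation: the chiral dioxirane epoxidises the only electron-rich alkene through a spiro transition state, and reagent control should place oxygen on the ring face anti to the C4 substituent (new centres C1 and C2); the butenolide alkene is too electron-poor to react.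

Step 7
Reactants: 10 (5R)-5-methyl-5-[(1S,4S,6R)-1-methyl-7-oxabicyclo[4.1.0]heptan-4-yl]furan-2(5H)-one
Product: 11 (5R)-5-[(1S,3R,4R)-4-bromo-3-hydroxy-4-methylcyclohexyl]-5-methylfuran-2(5H)-one
Conditions: 48% aq. HBr (1.2 equiv), Et2O, −20 °C
Reagents that add atoms: hydrogen bromide Br
Why: Acid-mediated epoxide opening: bromide attacks the tertiary C1 with inversion in the trans-diaxial (Fürst–Plattner) mode, which for this epoxide diastereomer is also the Markovnikov carbon, giving the tertiary bromide anti to the C2 hydroxyl.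

Step 8
Reactants: 11 (5R)-5-[(1S,3R,4R)-4-bromo-3-hydroxy-4-methylcyclohexyl]-5-methylfuran-2(5H)-one
Product: 13 (5R)-5-[(1S,3S,4S)-3-bromo-4-chloro-4-methylcyclohexyl]-5-methylfuran-2(5H)-one, via bromonium chloride 12 (not isolated)
Conditions: PPh3, N-chlorosuccinimide, CH2Cl2, −20 °C to rt
Reagents that add atoms: N-chlorosuccinimide O=C1CCC(=O)N1Cl
Why: Appel-type activation of the C2 hydroxyl with 1,2-bromine shift: the anti-periplanar bromine displaces the activated oxygen to give bromonium ion 12 on the face syn to the side chain, and chloride opens it at the tertiary C1 from the opposite face, so that C2–Br (inversion) and C1–Cl (net retention) end trans-diequatorial.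

Step 9
Reactants: 13 (5R)-5-[(1S,3S,4S)-3-bromo-4-chloro-4-methylcyclohexyl]-5-methylfuran-2(5H)-one
Product: 14 (5R)-5-[(1S,3S,4S)-3-bromo-4-chloro-4-methylcyclohexyl]-5-methyl-2,5-dihydrofuran-2-ol (both anomers)
Conditions: DIBAL-H (1.1 equiv), CH2Cl2, −78 °C; Rochelle salt work-up
Reagents that add atoms: none
Why: Partial 1,2-reduction of the lactone to the lactol; the aluminium hemiacetal is stable at −78 °C, the alkyl halides are inert, and the new anomeric centre is lost in the next step.

Step 10
Reactants: 14 (5R)-5-[(1S,3S,4S)-3-bromo-4-chloro-4-methylcyclohexyl]-5-methyl-2,5-dihydrofuran-2-ol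
Product: 16 (2R,3Z)-2-[(1S,3S,4S)-3-bromo-4-chloro-4-methylcyclohexyl]-6-methylhepta-3,5-dien-2-ol, via hydroxy enal 15 (not isolated)
Conditions: i-PrPPh3I (3 equiv), n-BuLi, THF, 0 °C; then 14, −78 °C to rt
Reagents that add atoms: isopropyltriphenylphosphonium iodide CC(C)[P+](c1ccccc1)(c1ccccc1)c1ccccc1.[I-]
Why: Wittig olefination of the ring-opened hydroxy enal 15 that is in equilibrium with the lactol; the Z geometry of C8=C9 is inherited from the butenolide ring and C11 carries two methyl groups, so no new stereoelement arises.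

Step 11
Reactants: 16 (2R,3Z)-2-[(1S,3S,4S)-3-bromo-4-chloro-4-methylcyclohexyl]-6-methylhepta-3,5-dien-2-ol
Product: 17 (1R)-1-[(1S,3S,4S)-3-bromo-4-chloro-4-methylcyclohexyl]-1-[(2R,3R)-3-(2-methylprop-1-en-1-yl)oxiran-2-yl]ethan-1-ol
Conditions: VO(acac)2 (5 mol%), t-BuOOH (1.5 equiv), 2,6-lutidine (cat.), CH2Cl2, 0 °C
Reagents that add atoms: tert-butyl hydroperoxide CC(C)(C)OO
Why: Hydroxyl-directed vanadium-catalysed epoxidation of the allylic C8=C9 alkene in preference to the remote trisubstituted one; with the Z alkene, A(1,3) strain puts the C7 methyl inside and the cyclohexyl group outside in the transition state, so oxygen should be delivered to the face that gives (R) at C8.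

Step 12
Reactants: 17 (1R)-1-[(1S,3S,4S)-3-bromo-4-chloro-4-methylcyclohexyl]-1-[(2R,3R)-3-(2-methylprop-1-en-1-yl)oxiran-2-yl]ethan-1-ol
Product: 18 (2R,3R)-2-[(1S,3S,4S)-3-bromo-4-chloro-4-methylcyclohexyl]-6-methylhept-5-ene-2,3-diol
Conditions: DIBAL-H (3 equiv), CH2Cl2/hexane, −78 to −20 °C
Reagents that add atoms: none
Why: Regioselective reductive opening of a 2,3-epoxy alcohol that is also a vinyl epoxide: the aluminium-coordinated epoxide takes hydride at the allylic C9 (C-3 of the epoxy alcohol), giving the 1,2-diol with C8 untouched.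

Step 13
Reactants: 18 (2R,3R)-2-[(1S,3S,4S)-3-bromo-4-chloro-4-methylcyclohexyl]-6-methylhept-5-ene-2,3-diol
Product: 19 (2R,3R)-2-[(1S,3S,4S)-3-bromo-4-chloro-4-methylcyclohexyl]-2-hydroxy-6-methylhept-5-en-3-yl acetate
Conditions: Ac2O, pyridine, DMAP (cat.), CH2Cl2, 0 °C
Reagents that add atoms: acetic anhydride CC(=O)OC(C)=O
Why: Chemoselective DMAP-catalysed acylation of the secondary hydroxyl; the tertiary C7 hydroxyl is too hindered and is kept for ring closure, and the free C8 hydroxyl can no longer compete in the next step.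

Step 14
Reactants: 19 (2R,3R)-2-[(1S,3S,4S)-3-bromo-4-chloro-4-methylcyclohexyl]-2-hydroxy-6-methylhept-5-en-3-yl acetate
Product: 21 8-acetylcaespitol, (2R,3R,5R)-5-bromo-2-[(1S,3S,4S)-3-bromo-4-chloro-4-methylcyclohexyl]-2,6,6-trimethyloxan-3-yl acetate, via bromonium ion 20 (not isolated)
Conditions: NBS (1.2 equiv), (CF3)2CHOH, 4 Å MS, 0 °C, dark
Reagents that add atoms: N-bromosuccinimide O=C1CCC(=O)N1Br
Why: 6-endo bromoetherification: bromonium ion 20 is opened at the tertiary C11 (Markovnikov) by the C7 hydroxyl through a chair transition state with bromine and the cyclohexyl group equatorial and the C7 methyl axial, which sets (R) at C10; the other chair would put the cyclohexyl group axial against a C11 methyl.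

**Compound list**

1 | (E)-but-2-enal (crotonaldehyde) | C/C=C/C=O | starting material
2 | 2-methylhexa-1,5-diene | C=CCCC(C)=C | starting material
3 | (2E)-6-methylhepta-2,6-dienal | O=C/C=C/CCC(C)=C | intermediate
4 | 5-methylfuran-2(3H)-one (α-angelica lactone) | CC1=CCC(=O)O1 | starting material
5 | trimethyl[(5-methylfuran-2-yl)oxy]silane | Cc1ccc(O[Si](C)(C)C)o1 | intermediate
6 | iminium 2,4-dinitrobenzoate from 3 and (2R,5R)-5-benzyl-2-tert-butyl-3-methylimidazolidin-4-one | C=C(C)CC/C=C/C=[N+]1[C@@H](C(C)(C)C)N(C)C(=O)[C@H]1Cc1ccccc1.[O-]C(=O)c1ccc(cc1[N+](=O)[O-])[N+](=O)[O-] | intermediate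
7 | (3S)-6-methyl-3-[(2R)-2-methyl-5-oxo-2,5-dihydrofuran-2-yl]hept-6-enal | O=CC[C@H](CCC(C)=C)[C@]1(C)C=CC(=O)O1 | intermediate
8 | (5R)-5-methyl-5-[(4S)-7-methylocta-1,7-dien-4-yl]furan-2(5H)-one | C=CC[C@H](CCC(C)=C)[C@]1(C)C=CC(=O)O1 | intermediate
9 | (5R)-5-methyl-5-[(1S)-4-methylcyclohex-3-en-1-yl]furan-2(5H)-one | O=C1C=C[C@](C)(O1)[C@H]1CCC(C)=CC1 | intermediate
10 | (5R)-5-methyl-5-[(1S,4S,6R)-1-methyl-7-oxabicyclo[4.1.0]heptan-4-yl]furan-2(5H)-one | O=C1C=C[C@](C)(O1)[C@H]1CC[C@]2(C)O[C@@H]2C1 | intermediate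
11 | (5R)-5-[(1S,3R,4R)-4-bromo-3-hydroxy-4-methylcyclohexyl]-5-methylfuran-2(5H)-one | O=C1C=C[C@](C)(O1)[C@H]1CC[C@@](C)(Br)[C@H](O)C1 | intermediate
12 | bromonium chloride bridging ring C1 and C2 on the face syn to the side chain | O=C1C=C[C@](C)(O1)[C@H]1CC[C@@]2(C)[Br+][C@H]2C1.[Cl-] | intermediate
13 | (5R)-5-[(1S,3S,4S)-3-bromo-4-chloro-4-methylcyclohexyl]-5-methylfuran-2(5H)-one | O=C1C=C[C@](C)(O1)[C@H]1CC[C@](C)(Cl)[C@@H](Br)C1 | intermediate
14 | (5R)-5-[(1S,3S,4S)-3-bromo-4-chloro-4-methylcyclohexyl]-5-methyl-2,5-dihydrofuran-2-ol (both anomers) | OC1C=C[C@](C)(O1)[C@H]1CC[C@](C)(Cl)[C@@H](Br)C1 | intermediate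
15 | (2Z,4R)-4-[(1S,3S,4S)-3-bromo-4-chloro-4-methylcyclohexyl]-4-hydroxypent-2-enal | O=C/C=C\[C@](C)(O)[C@H]1CC[C@](C)(Cl)[C@@H](Br)C1 | intermediate
16 | (2R,3Z)-2-[(1S,3S,4S)-3-bromo-4-chloro-4-methylcyclohexyl]-6-methylhepta-3,5-dien-2-ol | CC(C)=C/C=C\[C@](C)(O)[C@H]1CC[C@](C)(Cl)[C@@H](Br)C1 | intermediate
17 | (1R)-1-[(1S,3S,4S)-3-bromo-4-chloro-4-methylcyclohexyl]-1-[(2R,3R)-3-(2-methylprop-1-en-1-yl)oxiran-2-yl]ethan-1-ol | CC(C)=C[C@H]1O[C@H]1[C@](C)(O)[C@H]1CC[C@](C)(Cl)[C@@H](Br)C1 | intermediate
18 | (2R,3R)-2-[(1S,3S,4S)-3-bromo-4-chloro-4-methylcyclohexyl]-6-methylhept-5-ene-2,3-diol | CC(C)=CC[C@@H](O)[C@](C)(O)[C@H]1CC[C@](C)(Cl)[C@@H](Br)C1 | intermediate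
19 | (2R,3R)-2-[(1S,3S,4S)-3-bromo-4-chloro-4-methylcyclohexyl]-2-hydroxy-6-methylhept-5-en-3-yl acetate | CC(C)=CC[C@@H](OC(C)=O)[C@](C)(O)[C@H]1CC[C@](C)(Cl)[C@@H](Br)C1 | intermediate
20 | C10–C11 bromonium ion of 19 (succinimide counter-ion) | CC(=O)O[C@H](C[C@H]1[Br+]C1(C)C)[C@](C)(O)[C@H]1CC[C@](C)(Cl)[C@@H](Br)C1.O=C1CCC(=O)[N-]1 | intermediate
21 | 8-acetylcaespitol, (2R,3R,5R)-5-bromo-2-[(1S,3S,4S)-3-bromo-4-chloro-4-methylcyclohexyl]-2,6,6-trimethyloxan-3-yl acetate | CC(=O)O[C@@H]1C[C@@H](Br)C(C)(C)O[C@]1(C)[C@H]1CC[C@](C)(Cl)[C@@H](Br)C1 | target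

Total step count: 14. Longest linear sequence: 13 steps (steps 1 and 3–14).

**Steps most likely to fail**

Step 8. After activation of the C2 hydroxyl, chloride may open the bromonium ion at the secondary C2 instead of C1, or the tertiary axial bromide may lose HBr before the hydroxyl is activated. The fallback sets out from alkene 9 and returns at 13, replacing steps 6–8 by direct anti addition of BrCl (NBS with anhydrous HCl, CH2Cl2, −78 °C) to the ring alkene. Both faces take up Br+ and chloride opens each bromonium ion at the tertiary carbon, so 13 should form together with its trans-diaxial diastereomer (5R)-5-[(1S,3R,4R)-3-bromo-4-chloro-4-methylcyclohexyl]-5-methylfuran-2(5H)-one F1, which is likely the main component. 13 would be separated by chromatography, so this approach trades selectivity for the absence of any hydroxyl activation.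

Step 14. Br+ may be transferred to both faces of the prenyl alkene (C10 epimer), and the C7 hydroxyl may close 5-exo at C10 to an oxolane. The fallback sets out from 19 and returns at 21 through the same ion 20, now generated on one face only. Shi epoxidation of the prenyl alkene with the enantiomer of the ketone used in step 6 should give (2R,3R)-3-[(1S,3S,4S)-3-bromo-4-chloro-4-methylcyclohexyl]-1-[(2S)-3,3-dimethyloxiran-2-yl]-3-hydroxybutan-2-yl acetate F2. HBr opening at the tertiary carbon should give (2R,3R,5S)-6-bromo-2-[(1S,3S,4S)-3-bromo-4-chloro-4-methylcyclohexyl]-2,5-dihydroxy-6-methylheptan-3-yl acetate F3. Triflation of the secondary hydroxyl (Tf2O, 2,6-di-tert-butylpyridine, CH2Cl2, −78 °C) should give (2R,3R,5S)-6-bromo-2-[(1S,3S,4S)-3-bromo-4-chloro-4-methylcyclohexyl]-2-hydroxy-6-methyl-5-[(trifluoromethanesulfonyl)oxy]heptan-3-yl acetate F4. In F4 the anti bromine displaces triflate with inversion at C10 to give 20, which the C7 hydroxyl closes at C11.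

Step 6. The chiral dioxirane may discriminate the faces of the ring alkene poorly, since the substrate has no bias of its own, and the lactone may hydrolyse at the pH of the reaction. The fallback sets out from 9 and returns at 11. Unselective epoxidation with mCPBA (CH2Cl2, NaHCO3, 0 °C) should give 10 and its epimer (5R)-5-methyl-5-[(1R,4S,6S)-1-methyl-7-oxabicyclo[4.1.0]heptan-4-yl]furan-2(5H)-one F5, and the HBr opening of step 7 is run on the mixture. By the trans-diaxial rule 10 opens at C1 and F5 at C2, so 11 and the secondary bromide (5R)-5-[(1S,3R,4R)-3-bromo-4-hydroxy-4-methylcyclohexyl]-5-methylfuran-2(5H)-one F6 are constitutional isomers that should separate on silica.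

Further compounds
F1 | step 8 | (5R)-5-[(1S,3R,4R)-3-bromo-4-chloro-4-methylcyclohexyl]-5-methylfuran-2(5H)-one | O=C1C=C[C@](C)(O1)[C@H]1CC[C@@](C)(Cl)[C@H](Br)C1
F2 | step 14 | (2R,3R)-3-[(1S,3S,4S)-3-bromo-4-chloro-4-methylcyclohexyl]-1-[(2S)-3,3-dimethyloxiran-2-yl]-3-hydroxybutan-2-yl acetate | CC1(C)O[C@H]1C[C@@H](OC(C)=O)[C@](C)(O)[C@H]1CC[C@](C)(Cl)[C@@H](Br)C1
F3 | step 14 | (2R,3R,5S)-6-bromo-2-[(1S,3S,4S)-3-bromo-4-chloro-4-methylcyclohexyl]-2,5-dihydroxy-6-methylheptan-3-yl acetate | CC(C)(Br)[C@@H](O)C[C@@H](OC(C)=O)[C@](C)(O)[C@H]1CC[C@](C)(Cl)[C@@H](Br)C1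
F4 | step 14 | (2R,3R,5S)-6-bromo-2-[(1S,3S,4S)-3-bromo-4-chloro-4-methylcyclohexyl]-2-hydroxy-6-methyl-5-[(trifluoromethanesulfonyl)oxy]heptan-3-yl acetate | CC(C)(Br)[C@@H](OS(=O)(=O)C(F)(F)F)C[C@@H](OC(C)=O)[C@](C)(O)[C@H]1CC[C@](C)(Cl)[C@@H](Br)C1
F5 | step 6 | (5R)-5-methyl-5-[(1R,4S,6S)-1-methyl-7-oxabicyclo[4.1.0]heptan-4-yl]furan-2(5H)-one | O=C1C=C[C@](C)(O1)[C@H]1CC[C@@]2(C)O[C@H]2C1
F6 | step 6 | (5R)-5-[(1S,3R,4R)-3-bromo-4-hydroxy-4-methylcyclohexyl]-5-methylfuran-2(5H)-one | O=C1C=C[C@](C)(O1)[C@H]1CC[C@@](C)(O)[C@H](Br)C1
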